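The trap in this flask is to set the half-life of starting material by binding to free catalyst, 2.2 min on the forward step alone with the charges held, against the run of 10 min, and to call the run finished whatever the partner does.

    partner + catalyst intermediate A → catalyst intermediate B (k1 = 4.4 L mol⁻¹ s⁻¹)
    starting material + free catalyst ⇌ catalyst intermediate A (K2 = 11 L mol⁻¹, k2 = 11 L mol⁻¹ s⁻¹)
    catalyst intermediate C → catalyst intermediate D (k3 = 100 s⁻¹)
    catalyst intermediate D → free catalyst + target (k4 = 3.4 s⁻¹)
    catalyst intermediate B → by-product + catalyst intermediate C (k5 = 58 s⁻¹)
    starting material + by-product ⇌ idle adduct, settled at all times (K6 = 43 L mol⁻¹)

in all of them: starting material 0.094 M; free catalyst 0.47 mM; time 10 min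
- north-west: partner 0.170 M
- north: partner 0.250 M
- south: partner 0.380 M

- for by-product the idle adduct is counted in
- what has gone from starting material into another species counts as reacted, even if it can come back
- run time (north-west): 10 min

- part of the starting material that has reacted at the end, north-west
- part of the starting material that has reacted at the end, north
- part of the starting material that has reacted at the end, south
- what raising the concentration of partner from its lowest to its highest value here does to the part of the starting material that has reacted (changes below 5 percentage points count as none) (no change / it falls / it rises)

*Why is binding not yet conversion?* Catalyst intermediate A has two exits. It falls back to starting material and free catalyst at 1.00 s⁻¹, the binding constant over its equilibrium constant. Or partner captures it, at 0.748 s⁻¹ in north-west, 1.10 s⁻¹ in north and 1.67 s⁻¹ in south.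

*Where does control change hands?* Where the exits are equal, at partner 0.227 M. North-west is charged below that crossing, north and south above it.

*What do you carry?* In south 62.6% of catalyst intermediate A goes forward: this is the capture share, capture over capture plus return. It is 42.8% in north-west and 52.4% in north.

*And the clock?* Share times binding constant times catalyst charge is a pseudo-first-order constant: 0.133 min⁻¹ in north-west, 0.162 min⁻¹ in north, 0.194 min⁻¹ in south. Over the run my reckoning gives 73.5%, 80.3% and 85.6% reacted, a rise of 12 percentage points, more than the 5 points that counts.

*Release from catalyst intermediate D, at 3.4 s⁻¹, is slower than the two steps before it. Why ignore it?* It is faster than capture even in south, and faster than binding at the charge, 1.03 s⁻¹.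

*Your weak spot?* The idle adduct. Its equilibrium constant times starting material at the start is 4.0, so by-product binds starting material strongly. That counts as reacted yet takes starting material out of the cycle, and I held partner and free catalyst at their charges as well.

The forecast gives 71% (66% to 76%), 79% (74% to 83%) and 84% (79% to 88%), with the trend "it rises": “more partner raises conversion only moderately”. Each figure lies below mine.

The simulation gives 71.2%, 78.7% and 83.9%, and it rises by 13 points. At 10.0 min in south, free catalyst, the resting state, holds 90.9% of the catalyst charged, and catalyst intermediate A 6.24%. With 85.1% of the partner left there, the capture share of south has moved from 62.6% to 58.7%. Read south early, at 2.5 min: the same constant gives 38.4% reacted. The computed result is 42.6%, with idle adduct at 17.5%.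

(The constants used here were drawn at random within sensible limits; the result is computed.)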